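**Retrosynthetic overview**

1. Locants: C1 enoate carbonyl, C2=C3, C4, ring O–C5–C6(=O)–C7(OH)=C8–C16H2, side chain C9–C14. The target comes from its O13-triethylsilyl ether/tert-butyl ester by one acidolysis.
2. C8–C9 (and E-C10=C11) are made by Mitsunobu O7–C11 etherification of the ring diosphenol with a 1-alken-3-ol, followed in the same flask by Claisen [3,3] shift and enolisation. The enabling feature is the enolised 6,7-dione of the pyranone ring: O7 sits on the C7=C8 enol, so its C11 ether is an allyl vinyl ether (C8=C7–O7–C11–C10=C9) that delivers C9 to C8 and returns the C7 carbonyl.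
3. The diosphenol comes from the ring enone (1,4-hydrosilylation/Rubottom oxidation, then acyloin oxidation); the enone ester comes from the enone acid and tert-butyl 6-bromohexanoate.
4. Ring formation: the dihydropyranone, the only ring, arises by Achmatowicz ring expansion of a furyl carbinol and hemiacetal reduction. The carbinol comes from furfural and a senecioate silyl dienolate by asymmetric vinylogous Mukaiyama aldol addition, which sets C5.
5. The 1-alken-3-ol comes from ethyl (S)-3-hydroxybutanoate (C13 from the pool): Fráter–Seebach methylation sets C12, then silylation, reduction and vinyl addition (C11 unselective, erased later).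

Key step: step 12

Assumption: the 7-enol drawn for the target is taken as the isolable tautomer of the ring 6,7-dione, and C5 as configurationally stable under neutral and acidic conditions; all steps after ring-dione formation therefore avoid free base.
Assumption: tert-butyl 3-methylbut-2-enoate and tert-butyl 6-bromohexanoate are taken as catalogue compounds.

**Route**

Step 1
Reactants: 1 ethyl (S)-3-hydroxybutanoate
Product: 2 ethyl (2S,3S)-3-hydroxy-2-methylbutanoate
Conditions: LiN(i-Pr)2 (2.2 equiv), THF, −50 → −20 °C; MeI, DMPU, −78 → 0 °C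
Reagents that add atoms: iodomethane, CI
Why: Fráter–Seebach alkylation, in which the chelated lithium alkoxide–enolate dianion is methylated anti to the C3 methyl group, setting the new centre (later C12) relative to the pool-derived carbinol (later C13).

Step 2
Reactants: 2 ethyl (2S,3S)-3-hydroxy-2-methylbutanoate
Product: 3 ethyl (2S,3S)-2-methyl-3-(triethylsilyloxy)butanoate
Conditions: Et3SiCl, imidazole, CH2Cl2, 0 °C → rt
Reagents that add atoms: chlorotriethylsilane, CC[Si](Cl)(CC)CC
Why: Standard silylation of a secondary alcohol, which touches no stereocentre and gives an ether that survives hydride, Grignard and Mitsunobu conditions but falls to acid at the end.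

Step 3
Reactants: 3 ethyl (2S,3S)-2-methyl-3-(triethylsilyloxy)butanoate
Product: 4 (2S,3S)-2-methyl-3-(triethylsilyloxy)butanal
Conditions: i-Bu2AlH (1.05 equiv), CH2Cl2, −78 °C; aq potassium sodium tartrate
Reagents that add atoms: none
Why: Partial reduction of the ester to the aldehyde through the aluminium hemiacetal, which is stable at low temperature, so the α-centre is not enolised.

Step 4
Reactants: 4 (2S,3S)-2-methyl-3-(triethylsilyloxy)butanal
Product: 5 (3RS,4R,5S)-4-methyl-5-(triethylsilyloxy)hex-1-en-3-ol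
Conditions: CH2=CHMgBr, THF, −78 → 0 °C
Reagents that add atoms: vinylmagnesium bromide, C=C[Mg]Br
Why: Grignard 1,2-addition to the aldehyde, giving the carbinol centre (later C11) as an epimer mixture, which is acceptable because this centre is destroyed in step 12.

Step 5
Reactants: 6 tert-butyl 3-methylbut-2-enoate
Product: 7 1-tert-butoxy-1-(tert-butyldimethylsilyloxy)-3-methylbuta-1,3-diene
Conditions: LiN(i-Pr)2, THF/DMPU, −78 °C; t-BuMe2SiCl, −78 °C → rt
Reagents that add atoms: tert-butyldimethylsilyl chloride, CC(C)(C)[Si](C)(C)Cl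
Why: γ-Deprotonation of the senecioate and O-silylation of the extended enolate give the silyl dienolate (vinylketene acetal formation).

Step 6
Reactants: 7 1-tert-butoxy-1-(tert-butyldimethylsilyloxy)-3-methylbuta-1,3-diene; 8 furfural (furan-2-carbaldehyde)
Product: 9 tert-butyl (2E,5S)-5-(furan-2-yl)-5-hydroxy-3-methylpent-2-enoate
Conditions: SiCl4 (1.1 equiv), chiral bisphosphoramide (5 mol %; two N,N'-dimethyl-1,1'-binaphthyl-2,2'-diamine phosphoramide units joined by a pentane-1,5-diylbis(methylamino) linker, antipode chosen for Si-face attack), i-Pr2NEt (10 mol %), CH2Cl2, −78 °C; aq NaHCO3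
Reagents that add atoms: none
Why: Catalytic enantioselective vinylogous Mukaiyama aldol addition (Lewis-base-activated SiCl4), in which the dienolate reacts through its γ-carbon on the Si face of the aldehyde held in the chiral phosphoramide–silicon complex, setting the (S)-carbinol (later C5) and giving the E-enoate directly.

Step 7
Reactants: 9 tert-butyl (2E,5S)-5-(furan-2-yl)-5-hydroxy-3-methylpent-2-enoate
Product: 10 tert-butyl (2E)-4-[(2S,6RS)-6-hydroxy-3-oxo-3,6-dihydro-2H-pyran-2-yl]-3-methylbut-2-enoate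
Conditions: NBS (1.05 equiv), NaHCO3, NaOAc, THF/H2O (4:1), 0 °C
Reagents that add atoms: water, O
Why: Achmatowicz oxidative ring expansion, in which the furan is opened to the cis-enedione and closed by the carbinol oxygen to the six-membered hemiacetal; the carbinol centre is carried over unchanged as C5 and the anomeric centre is an inconsequential mixture.

Step 8
Reactants: 10 tert-butyl (2E)-4-[(2S,6RS)-6-hydroxy-3-oxo-3,6-dihydro-2H-pyran-2-yl]-3-methylbut-2-enoate
Product: 12 (2E)-3-methyl-4-[(2S)-3-oxo-3,6-dihydro-2H-pyran-2-yl]but-2-enoic acid, via tert-butyl ester enone 11 (not isolated)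
Conditions: Et3SiH (2 equiv), CF3CO2H, CH2Cl2, −40 → 0 °C; then rt
Reagents that add atoms: none
Why: Ionic hydrogenation of the hemiacetal through the ring oxocarbenium ion removes the anomeric hydroxyl, and continued acidolysis of the tert-butyl ester (loss of isobutene) frees the enoic acid without affecting C5.

Step 9
Reactants: 12 (2E)-3-methyl-4-[(2S)-3-oxo-3,6-dihydro-2H-pyran-2-yl]but-2-enoic acid; 13 tert-butyl 6-bromohexanoate
Product: 14 6-tert-butoxy-6-oxohexyl (2E)-3-methyl-4-[(2S)-3-oxo-3,6-dihydro-2H-pyran-2-yl]but-2-enoate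
Conditions: KHCO3, KI (cat.), DMF, rt
Reagents that add atoms: none
Why: SN2 O-alkylation of the potassium carboxylate by the primary bromide, which avoids carboxyl activation (and thus E/Z scrambling of the enoate) and uses a base too weak to epimerise C5.

Step 10
Reactants: 14 6-tert-butoxy-6-oxohexyl (2E)-3-methyl-4-[(2S)-3-oxo-3,6-dihydro-2H-pyran-2-yl]but-2-enoate
Product: 17 6-tert-butoxy-6-oxohexyl (2E)-4-[(2S,4RS)-4-hydroxy-3-oxooxan-2-yl]-3-methylbut-2-enoate, via silyl enol ether 15 (not isolated), via silyloxy ketone 16 (not isolated)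
Conditions: Et3SiH, RhCl(PPh3)3 (2 mol %), THF, 50 °C; then mCPBA, NaHCO3, CH2Cl2, −20 °C; then 1 M aq HCl, THF, 0 °C
Reagents that add atoms: 3-chloroperoxybenzoic acid, O=C(OO)c1cccc(Cl)c1
Why: Rhodium-catalysed 1,4-hydrosilylation of the enone gives the C6=C7 silyl enol ether regiospecifically, and Rubottom oxidation (epoxidation, silyl migration, hydrolysis) places the hydroxyl on C7; the new C7 centre is formed without control and is removed in step 11.

Step 11
Reactants: 17 6-tert-butoxy-6-oxohexyl (2E)-4-[(2S,4RS)-4-hydroxy-3-oxooxan-2-yl]-3-methylbut-2-enoate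
Product: 19 6-tert-butoxy-6-oxohexyl (2E)-4-[(2S)-4-hydroxy-3-oxo-3,6-dihydro-2H-pyran-2-yl]-3-methylbut-2-enoate, via ring diketone 18 (not isolated)
Conditions: Dess–Martin periodinane (1.2 equiv), NaHCO3, CH2Cl2, 0 °C → rt
Reagents that add atoms: none
Why: Oxidation of the acyloin to the 1,2-diketone, which enolises toward C8 to the hydrogen-bonded conjugated enol (diosphenol) under conditions that do not epimerise C5.

Step 12
Reactants: 19 6-tert-butoxy-6-oxohexyl (2E)-4-[(2S)-4-hydroxy-3-oxo-3,6-dihydro-2H-pyran-2-yl]-3-methylbut-2-enoate (1.1 equiv); 5 (3RS,4R,5S)-4-methyl-5-(triethylsilyloxy)hex-1-en-3-ol (1.0 equiv)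
Product: 22 6-tert-butoxy-6-oxohexyl (2E)-4-{(2S)-4-hydroxy-5-[(2E,4R,5S)-4-methyl-5-(triethylsilyloxy)hex-2-en-1-yl]-3-oxo-3,6-dihydro-2H-pyran-2-yl}-3-methylbut-2-enoate, via allyl vinyl ether 20 (not isolated), via rearranged ring diketone 21 (not isolated)
Conditions: PPh3 (1.1 equiv), DIAD (1.1 equiv), toluene, 0 °C → rt; then 100 °C in the same flask
Reagents that add atoms: none
Why: The PPh3/DIAD betaine deprotonates the acidic enol O7–H of 19 and turns the C11 hydroxyl of 5 into an oxyphosphonium leaving group, so that SN2 attack of O7 at C11 gives the allyl vinyl ether 20 (C8=C7–O7–C11–C10=C9); on heating, 20 undergoes a concerted chair-like [3,3]-sigmatropic (Claisen) shift that forms C8–C9, cleaves O7–C11 and returns the C7 carbonyl in 21, whose C8–H then enolises to the conjugated, hydrogen-bonded enol 22. The closest known reaction types are the Mitsunobu etherification of acidic enols and phenols with 1-alken-3-ols and the Claisen rearrangement of 2-allyloxy-2-enones (diosphenol allyl ethers) to 3-allyl-1,2-diones, here run in one flask. No ring is closed; the pyranone ring is a spectator that only supplies the enol. No new stereocentre survives: C8 is stereogenic only in 21 and is erased by enolisation, the C11 centre of either epimer of 5 is consumed, and the E geometry of C10=C11 is controlled by the chair transition state, in which the branched C12 substituent on C11 lies pseudo-equatorial to avoid a 1,3-diaxial clash with C6 on C7. The step needs O- rather than C-alkylation and SN2 rather than SN2' in the ether formation (secured by the hard oxyphosphonium electrophile, by keeping 5 limiting, and by the slower rearrangement of any linear SN2' ether, which stays behind as a neutral, separable by-product), a pericyclic rather than ionic shift (neutral non-polar medium, no Lewis acid), and enolisation toward C8 rather than C5 (no free base, so C5–H and the C5 configuration stay untouched).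

Step 13
Reactants: 22 6-tert-butoxy-6-oxohexyl (2E)-4-{(2S)-4-hydroxy-5-[(2E,4R,5S)-4-methyl-5-(triethylsilyloxy)hex-2-en-1-yl]-3-oxo-3,6-dihydro-2H-pyran-2-yl}-3-methylbut-2-enoate
Product: 23 6-{[(2E)-4-{(2S)-4-hydroxy-5-[(2E,4R,5S)-5-hydroxy-4-methylhex-2-en-1-yl]-3-oxo-3,6-dihydro-2H-pyran-2-yl}-3-methylbut-2-enoyl]oxy}hexanoic acid (6,7-diketothiomarinolic acid C6)
Conditions: CF3CO2H/CH2Cl2/H2O (30:68:2), 0 °C → rt; toluene azeotrope
Reagents that add atoms: none
Why: Brønsted acidolysis removes the triethylsilyl ether (protodesilylation) and the tert-butyl ester (loss of isobutene) in one operation, with no base present and no stereocentre involved.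

**Compound list**

1 | ethyl (S)-3-hydroxybutanoate | CCOC(=O)C[C@H](C)O | starting material
2 | ethyl (2S,3S)-3-hydroxy-2-methylbutanoate | CCOC(=O)[C@@H](C)[C@H](C)O | intermediate
3 | ethyl (2S,3S)-2-methyl-3-(triethylsilyloxy)butanoate | CCOC(=O)[C@@H](C)[C@H](C)O[Si](CC)(CC)CC | intermediate
4 | (2S,3S)-2-methyl-3-(triethylsilyloxy)butanal | O=C[C@@H](C)[C@H](C)O[Si](CC)(CC)CC | intermediate
5 | (3RS,4R,5S)-4-methyl-5-(triethylsilyloxy)hex-1-en-3-ol (C3 epimer mixture) | C=CC(O)[C@@H](C)[C@H](C)O[Si](CC)(CC)CC | intermediate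
6 | tert-butyl 3-methylbut-2-enoate | CC(C)=CC(=O)OC(C)(C)C | starting material
7 | 1-tert-butoxy-1-(tert-butyldimethylsilyloxy)-3-methylbuta-1,3-diene | C=C(C)C=C(OC(C)(C)C)O[Si](C)(C)C(C)(C)C | intermediate
8 | furfural (furan-2-carbaldehyde) | O=Cc1ccco1 | starting material
9 | tert-butyl (2E,5S)-5-(furan-2-yl)-5-hydroxy-3-methylpent-2-enoate | C/C(=C\C(=O)OC(C)(C)C)C[C@H](O)c1ccco1 | intermediate
10 | tert-butyl (2E)-4-[(2S,6RS)-6-hydroxy-3-oxo-3,6-dihydro-2H-pyran-2-yl]-3-methylbut-2-enoate | C/C(=C\C(=O)OC(C)(C)C)C[C@@H]1OC(O)C=CC1=O | intermediate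
11 | tert-butyl (2E)-3-methyl-4-[(2S)-3-oxo-3,6-dihydro-2H-pyran-2-yl]but-2-enoate (not isolated) | C/C(=C\C(=O)OC(C)(C)C)C[C@@H]1OCC=CC1=O | intermediate
12 | (2E)-3-methyl-4-[(2S)-3-oxo-3,6-dihydro-2H-pyran-2-yl]but-2-enoic acid | C/C(=C\C(=O)O)C[C@@H]1OCC=CC1=O | intermediate
13 | tert-butyl 6-bromohexanoate | CC(C)(C)OC(=O)CCCCCBr | starting material
14 | 6-tert-butoxy-6-oxohexyl (2E)-3-methyl-4-[(2S)-3-oxo-3,6-dihydro-2H-pyran-2-yl]but-2-enoate | C/C(=C\C(=O)OCCCCCC(=O)OC(C)(C)C)C[C@@H]1OCC=CC1=O | intermediate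
15 | 6-tert-butoxy-6-oxohexyl (2E)-3-methyl-4-[(2S)-3-(triethylsilyloxy)-5,6-dihydro-2H-pyran-2-yl]but-2-enoate (not isolated) | C/C(=C\C(=O)OCCCCCC(=O)OC(C)(C)C)C[C@@H]1OCCC=C1O[Si](CC)(CC)CC | intermediate
16 | 6-tert-butoxy-6-oxohexyl (2E)-3-methyl-4-[(2S,4RS)-3-oxo-4-(triethylsilyloxy)oxan-2-yl]but-2-enoate (not isolated) | C/C(=C\C(=O)OCCCCCC(=O)OC(C)(C)C)C[C@@H]1OCCC(O[Si](CC)(CC)CC)C1=O | intermediate
17 | 6-tert-butoxy-6-oxohexyl (2E)-4-[(2S,4RS)-4-hydroxy-3-oxooxan-2-yl]-3-methylbut-2-enoate | C/C(=C\C(=O)OCCCCCC(=O)OC(C)(C)C)C[C@@H]1OCCC(O)C1=O | intermediate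
18 | 6-tert-butoxy-6-oxohexyl (2E)-4-[(2S)-3,4-dioxooxan-2-yl]-3-methylbut-2-enoate (not isolated) | C/C(=C\C(=O)OCCCCCC(=O)OC(C)(C)C)C[C@@H]1OCCC(=O)C1=O | intermediate
19 | 6-tert-butoxy-6-oxohexyl (2E)-4-[(2S)-4-hydroxy-3-oxo-3,6-dihydro-2H-pyran-2-yl]-3-methylbut-2-enoate (diosphenol) | C/C(=C\C(=O)OCCCCCC(=O)OC(C)(C)C)C[C@@H]1OCC=C(O)C1=O | intermediate
20 | 6-tert-butoxy-6-oxohexyl (2E)-3-methyl-4-[(2S)-4-{[(3RS,4R,5S)-4-methyl-5-(triethylsilyloxy)hex-1-en-3-yl]oxy}-3-oxo-3,6-dihydro-2H-pyran-2-yl]but-2-enoate (not isolated) | C/C(=C\C(=O)OCCCCCC(=O)OC(C)(C)C)C[C@@H]1OCC=C(OC(C=C)[C@@H](C)[C@H](C)O[Si](CC)(CC)CC)C1=O | intermediate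
21 | 6-tert-butoxy-6-oxohexyl (2E)-3-methyl-4-{(2S,5RS)-5-[(2E,4R,5S)-4-methyl-5-(triethylsilyloxy)hex-2-en-1-yl]-3,4-dioxooxan-2-yl}but-2-enoate (not isolated) | C/C(=C\C(=O)OCCCCCC(=O)OC(C)(C)C)C[C@@H]1OCC(C/C=C/[C@@H](C)[C@H](C)O[Si](CC)(CC)CC)C(=O)C1=O | intermediate
22 | 6-tert-butoxy-6-oxohexyl (2E)-4-{(2S)-4-hydroxy-5-[(2E,4R,5S)-4-methyl-5-(triethylsilyloxy)hex-2-en-1-yl]-3-oxo-3,6-dihydro-2H-pyran-2-yl}-3-methylbut-2-enoate | C/C(=C\C(=O)OCCCCCC(=O)OC(C)(C)C)C[C@@H]1OCC(C/C=C/[C@@H](C)[C@H](C)O[Si](CC)(CC)CC)=C(O)C1=O | intermediate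
23 | 6-{[(2E)-4-{(2S)-4-hydroxy-5-[(2E,4R,5S)-5-hydroxy-4-methylhex-2-en-1-yl]-3-oxo-3,6-dihydro-2H-pyran-2-yl}-3-methylbut-2-enoyl]oxy}hexanoic acid (6,7-diketothiomarinolic acid C6) | C/C(=C\C(=O)OCCCCCC(=O)O)C[C@@H]1OCC(C/C=C/[C@@H](C)[C@H](C)O)=C(O)C1=O | target

**Step count and risks**

Total step count: 13. Longest linear sequence: 9 steps (steps 5–13, from tert-butyl 3-methylbut-2-enoate); the branch to 5 is 4 steps (steps 1–4).

Steps most likely to fail:

1. Step 12. The etherification at the hindered, α-branched C11 carbinol may proceed with allylic transposition (SN2') or elimination of the oxyphosphonium intermediate, and the rearranged diketone may enolise in the wrong direction (toward C5). The fallback sets out from 19 (and 4) and comes back at 22. Mitsunobu etherification of 19 with allyl alcohol (PPh3, DIAD, toluene), which has no regiochemical ambiguity, should give the O-allyl enol ether F1. Heating in toluene should bring about the Claisen shift to the C8-allyl ring diketone F2, which should enolise to the C8-allyl diosphenol F3. In parallel, aldehyde 4 is methylenated (Ph3P=CH2, THF, Wittig) to the terminal alkene F4. Cross-metathesis of F3 with excess F4 (second-generation Hoveyda–Grubbs catalyst, CH2Cl2, 40 °C) should then build the E-C10=C11 bond and deliver 22.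

2. Step 13. The prolonged exposure to strong acid needed for the tert-butyl ester may cause loss of tautomeric or configurational integrity at the diosphenol/C5 or acylation of the C13 hydroxyl. The fallback sets out from 22 and comes back at 23, using two orthogonal cleavages instead of one acidolysis. Desilylation with HF·pyridine (THF/pyridine, 0 °C) should give the hydroxy tert-butyl ester F5. Non-protic dealkylation by silyl transfer (Me3SiOTf, 2,6-lutidine, CH2Cl2, −20 → 0 °C) should convert it to the tris(trimethylsilyl) derivative F6 (silyl ester, silyl enol ether, silyl ether). A pH 5 buffer work-up should hydrolyse F6 to 23.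

3. Step 10. The hydrosilylation may lose chemoselectivity (1,2-addition to the ketone or reduction of the enoate), or the peracid stage may over-oxidise. The fallback sets out from 14 and comes back at 17. Mukaiyama-type hydrogen-atom-transfer oxygenation of the enone (Mn(dpm)3 cat., PhSiH3, O2, i-PrOH/CH2Cl2, 0 °C) should give the C7 hydroperoxide F7, which is reduced in the same flask with P(OEt)3 to 17.

Further compounds
F1 | step 12 | 6-tert-butoxy-6-oxohexyl (2E)-3-methyl-4-[(2S)-3-oxo-4-(prop-2-en-1-yloxy)-3,6-dihydro-2H-pyran-2-yl]but-2-enoate | C/C(=C\C(=O)OCCCCCC(=O)OC(C)(C)C)C[C@@H]1OCC=C(OCC=C)C1=O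
F2 | step 12 | 6-tert-butoxy-6-oxohexyl (2E)-4-[(2S,5RS)-3,4-dioxo-5-(prop-2-en-1-yl)oxan-2-yl]-3-methylbut-2-enoate | C/C(=C\C(=O)OCCCCCC(=O)OC(C)(C)C)C[C@@H]1OCC(CC=C)C(=O)C1=O
F3 | step 12 | 6-tert-butoxy-6-oxohexyl (2E)-4-[(2S)-4-hydroxy-3-oxo-5-(prop-2-en-1-yl)-3,6-dihydro-2H-pyran-2-yl]-3-methylbut-2-enoate | C/C(=C\C(=O)OCCCCCC(=O)OC(C)(C)C)C[C@@H]1OCC(CC=C)=C(O)C1=O
F4 | step 12 | triethyl{[(2S,3R)-3-methylpent-4-en-2-yl]oxy}silane | C=C[C@@H](C)[C@H](C)O[Si](CC)(CC)CC
F5 | step 13 | 6-tert-butoxy-6-oxohexyl (2E)-4-{(2S)-4-hydroxy-5-[(2E,4R,5S)-5-hydroxy-4-methylhex-2-en-1-yl]-3-oxo-3,6-dihydro-2H-pyran-2-yl}-3-methylbut-2-enoate | C/C(=C\C(=O)OCCCCCC(=O)OC(C)(C)C)C[C@@H]1OCC(C/C=C/[C@@H](C)[C@H](C)O)=C(O)C1=O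
F6 | step 13 | trimethylsilyl 6-{[(2E)-3-methyl-4-{(2S)-5-[(2E,4R,5S)-4-methyl-5-(trimethylsilyloxy)hex-2-en-1-yl]-3-oxo-4-(trimethylsilyloxy)-3,6-dihydro-2H-pyran-2-yl}but-2-enoyl]oxy}hexanoate | C/C(=C\C(=O)OCCCCCC(=O)O[Si](C)(C)C)C[C@@H]1OCC(C/C=C/[C@@H](C)[C@H](C)O[Si](C)(C)C)=C(O[Si](C)(C)C)C1=O
F7 | step 10 | 6-tert-butoxy-6-oxohexyl (2E)-4-[(2S,4RS)-4-hydroperoxy-3-oxooxan-2-yl]-3-methylbut-2-enoate | C/C(=C\C(=O)OCCCCCC(=O)OC(C)(C)C)C[C@@H]1OCCC(OO)C1=O
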